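Ring C (cyclohexene C1'–C6') has a single alkene, C2'=C3', placed across the ring from the adjacent stereocentres C1' (which carries the 6-linked coumarin A) and quaternary C6' (which carries CH3 and C7'). The ring is therefore disconnected at that alkene: both centres are installed in an open chain by one iridium/amine allylation of an α-branched aldehyde, and ring-closing metathesis between the C1' vinyl group and an isopropenyl terminus then makes C2'=C3' and ring C in one operation without touching either centre. The metathesis precursor is the dienal (2R,3R)-3-(7-methoxy-2-oxochromen-6-yl)-2-methyl-2-(3-methylbut-3-enyl)pent-4-enal; its C7' aldehyde is afterwards methylenated and Heck-coupled with 8-iodo-7-methoxycoumarin (coumarin B).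

Key step: step 8

Assumption: in step 7 the (R)-ligand is taken, by analogy with the parent aryl vinyl carbinol/α-branched aldehyde system, to give the 3R centre of the (2R,3R) isomer. Each catalyst controls its own centre and both mirror-image forms of each are available, so the ligand would be exchanged if a pilot run showed the opposite sense; the amine's sense of induction is to be established on the same run.

Locants: C1' carries coumarin A, C3' carries CH3, C6' is quaternary, and C7'=C8' is the bridge to C8 of coumarin B.

Step 1
Reactants: 1 4-bromoresorcinol; 2 DL-malic acid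
Product: 3 6-bromo-7-hydroxychromen-2-one
Conditions: conc. H2SO4, 110–120 °C
Reagents that add atoms: none
Why: von Pechmann condensation, in which malic acid is decarbonylated to formylacetic acid that attacks the ring carbon para to one hydroxyl (the site between the two hydroxyls is hindered and the other ortho site is blocked by bromine) and lactonises to the coumarin.

Step 2
Reactants: 3 6-bromo-7-hydroxychromen-2-one
Product: 4 6-bromo-7-methoxychromen-2-one
Conditions: MeI, K2CO3, acetone, reflux
Reagents that add atoms: iodomethane, CI
Why: Williamson etherification of the acidic 7-hydroxyl, to which the lactone is inert under carbonate in acetone.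

Step 3
Reactants: 4 6-bromo-7-methoxychromen-2-one
Product: 5 7-methoxy-2-oxochromene-6-carbaldehyde
Conditions: Pd(OAc)2 (1 mol%), nBuP(1-adamantyl)2 (3 mol%), Me2NCH2CH2NMe2, CO/H2 (1:1, 5 bar), toluene, 100 °C
Reagents that add atoms: carbon monoxide, [C-]#[O+]
Why: Palladium-catalysed reductive carbonylation of an aryl bromide (oxidative addition, CO insertion, hydrogenolysis of the acylpalladium, amine as HBr acceptor), with the lactone and its conjugated alkene as spectators.

Step 4
Reactants: 5 7-methoxy-2-oxochromene-6-carbaldehyde
Product: 6 6-(1-hydroxyprop-2-enyl)-7-methoxychromen-2-one (racemic)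
Conditions: CH2=CHMgBr (1.1 equiv), THF, −78 °C; aq. NH4Cl
Reagents that add atoms: vinylmagnesium bromide, C=C[Mg]Br
Why: Grignard 1,2-addition to the aldehyde, which at −78 °C is far more electrophilic than the coumarin lactone; the carbinol is made racemic on purpose because both enantiomers converge in step 7.

Step 5
Reactants: 7 methyl propanoate; 8 4-bromo-2-methylbut-1-ene
Product: 10 methyl 2,5-dimethylhex-5-enoate (racemic), via lithium enolate 9 (not isolated)
Conditions: LiN(iPr)2, THF, −78 °C; then 8, DMPU, −78 → 0 °C
Reagents that add atoms: none
Why: Ester enolate alkylation (SN2) with a primary bromide, the polar cosolvent favouring substitution over elimination to isoprene.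

Step 6
Reactants: 10 methyl 2,5-dimethylhex-5-enoate
Product: 12 2,5-dimethylhex-5-enal (racemic), via aluminium hemiacetal 11 (not isolated)
Conditions: iBu2AlH (1.05 equiv), CH2Cl2, −78 °C; MeOH, then aq. potassium sodium tartrate
Reagents that add atoms: none
Why: Partial reduction of an ester, in which the tetrahedral aluminium hemiacetal persists at −78 °C and releases the aldehyde only on work-up.

Step 7
Reactants: 6 6-(1-hydroxyprop-2-enyl)-7-methoxychromen-2-one (racemic); 12 2,5-dimethylhex-5-enal (racemic, 2 equiv)
Product: 13 (2R,3R)-3-(7-methoxy-2-oxochromen-6-yl)-2-methyl-2-(3-methylbut-3-enyl)pent-4-enal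
Conditions: [Ir(cod)Cl]2 (3 mol%), (R)-BINOL-derived phosphoramidite of 5H-dibenzo[b,f]azepine (P,olefin ligand, 12 mol%), 9-amino-9-deoxy-epi-quinine or 9-amino-9-deoxy-epi-quinidine (10 mol%, the pseudoenantiomer chosen for the required 2R centre), Cl3CCO2H (50 mol%), ClCH2CH2Cl, 25 °C
Reagents that add atoms: none
Why: Stereodivergent iridium/amine dual catalysis (α-allylation of α-branched aldehydes with racemic aryl vinyl carbinols), in which the acid-promoted iridium complex ionises either enantiomer of 6 with loss of water to one (η3-allyl)iridium electrophile attacked at its substituted terminus under ligand control (C1'), while the cinchona primary amine converts either enantiomer of 12 into an enamine alkylated under amine control (quaternary C6'), so both racemates converge on one stereoisomer.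

Step 8
Reactants: 13 (2R,3R)-3-(7-methoxy-2-oxochromen-6-yl)-2-methyl-2-(3-methylbut-3-enyl)pent-4-enal
Product: 14 (1R,2R)-2-(7-methoxy-2-oxochromen-6-yl)-1,4-dimethylcyclohex-3-ene-1-carbaldehyde (aryl and formyl cis)
Conditions: second-generation Grubbs catalyst RuCl2(=CHPh)(H2IMes)(PCy3) (5 mol%), CH2Cl2 (0.01 M), 40 °C
Reagents that add atoms: none
Why: The ruthenium benzylidene first exchanges onto the unhindered monosubstituted C1' vinyl group, the new alkylidene adds intramolecularly to the 1,1-disubstituted isopropenyl alkene by [2+2] cycloaddition, and cycloreversion of the ruthenacyclobutane releases the C2'=C3' bond and a ruthenium methylidene that gives off ethylene irreversibly. The closest known reaction type is ring-closing metathesis of vinyl/isopropenyl 1,7-dienes to 1-methylcyclohexenes, including substrates that carry a free aldehyde. Ring C closes as a six-membered carbocycle by alkene–alkene metathesis between C2' and C3', and the fully substituted C6' next to the branched C1' biases the chain towards the folded conformer (gem-disubstituent effect), which offsets the sluggishness of forming a trisubstituted alkene. No stereocentre is created, and neither existing one is at risk, because C6' has no hydrogen and the C1' hydrogen is not alpha to a carbonyl. The step needs only site selectivity, which the substrate provides: initiation occurs at the sole monosubstituted alkene, the only ring within reach is six-membered, the electron-poor coumarin C3=C4 bond and the aldehyde do not engage the catalyst, and the styryl alkene has not yet been made.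

Step 9
Reactants: 14 (1R,2R)-2-(7-methoxy-2-oxochromen-6-yl)-1,4-dimethylcyclohex-3-ene-1-carbaldehyde
Product: 15 6-[(1S,6S)-6-ethenyl-3,6-dimethylcyclohex-2-en-1-yl]-7-methoxychromen-2-one (aryl and vinyl cis)
Conditions: Ph3PCH3Br (1.3 equiv), KN(SiMe3)2 (1.2 equiv), THF, 0 °C; then 14, −78 → 0 °C
Reagents that add atoms: methyltriphenylphosphonium bromide, C[P+](c1ccccc1)(c1ccccc1)c1ccccc1.[Br-]
Why: Wittig methylenation, in which the non-stabilised ylide (preformed with the salt in excess so that no free amide base remains) reacts with the aldehyde at low temperature much faster than with the vinylogous lactone, and the quaternary α-carbon excludes epimerisation.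

Step 10
Reactants: 16 umbelliferone (7-hydroxychromen-2-one)
Product: 17 7-hydroxy-8-iodochromen-2-one
Conditions: I2, KI, 20% aq. NH3, 0 °C → rt; then dil. HCl to pH 3
Reagents that add atoms: iodine, II
Why: Electrophilic aromatic iodination of the phenoxide, which in aqueous ammonia is directed to C8, the ortho position flanked by both ring oxygen substituents.

Step 11
Reactants: 17 7-hydroxy-8-iodochromen-2-one
Product: 18 8-iodo-7-methoxychromen-2-one
Conditions: MeI, K2CO3, acetone, reflux
Reagents that add atoms: iodomethane, CI
Why: Williamson etherification of the phenol, with the aryl iodide and lactone untouched.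

Step 12
Reactants: 15 6-[(1S,6S)-6-ethenyl-3,6-dimethylcyclohex-2-en-1-yl]-7-methoxychromen-2-one; 18 8-iodo-7-methoxychromen-2-one (1.2 equiv)
Product: 19 7-methoxy-8-[(E)-2-[(1S,2S)-2-(7-methoxy-2-oxochromen-6-yl)-1,4-dimethylcyclohex-3-en-1-yl]ethenyl]chromen-2-one (CNP0287121.2)
Conditions: Pd(OAc)2 (10 mol%), Bu4NCl, NaHCO3, DMF, 85 °C
Reagents that add atoms: none
Why: Mizoroki–Heck arylation, in which the arylpalladium iodide formed from 18 and zerovalent palladium inserts the terminal vinyl group with aryl on C8', and syn-β-hydride elimination can only use a C8' hydrogen because C6' is quaternary, giving the E-styrene while the trisubstituted ring alkene and the coumarin alkenes stay out of reach.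

Compound list
1 | 4-bromoresorcinol | Oc1ccc(Br)c(O)c1 | starting material
2 | DL-malic acid | OC(CC(=O)O)C(=O)O | starting material
3 | 6-bromo-7-hydroxychromen-2-one | Oc1cc2oc(=O)ccc2cc1Br | intermediate
4 | 6-bromo-7-methoxychromen-2-one | COc1cc2oc(=O)ccc2cc1Br | intermediate
5 | 7-methoxy-2-oxochromene-6-carbaldehyde | COc1cc2oc(=O)ccc2cc1C=O | intermediate
6 | 6-(1-hydroxyprop-2-enyl)-7-methoxychromen-2-one (racemic) | COc1cc2oc(=O)ccc2cc1C(O)C=C | intermediate
7 | methyl propanoate | CCC(=O)OC | starting material
8 | 4-bromo-2-methylbut-1-ene | C=C(C)CCBr | starting material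
9 | lithium enolate of methyl propanoate (lithium 1-methoxyprop-1-en-1-olate, not isolated) | CC=C(OC)O[Li] | intermediate
10 | methyl 2,5-dimethylhex-5-enoate (racemic) | COC(=O)C(C)CCC(C)=C | intermediate
11 | diisobutylaluminium 1-methoxy-2,5-dimethylhex-5-en-1-olate (tetrahedral hemiacetal, not isolated) | COC(O[Al](CC(C)C)CC(C)C)C(C)CCC(C)=C | intermediate
12 | 2,5-dimethylhex-5-enal (racemic) | O=CC(C)CCC(C)=C | intermediate
13 | (2R,3R)-3-(7-methoxy-2-oxochromen-6-yl)-2-methyl-2-(3-methylbut-3-enyl)pent-4-enal | COc1cc2oc(=O)ccc2cc1[C@@H](C=C)[C@@](C)(CCC(C)=C)C=O | intermediate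
14 | (1R,2R)-2-(7-methoxy-2-oxochromen-6-yl)-1,4-dimethylcyclohex-3-ene-1-carbaldehyde | COc1cc2oc(=O)ccc2cc1[C@H]1C=C(C)CC[C@@]1(C)C=O | intermediate
15 | 6-[(1S,6S)-6-ethenyl-3,6-dimethylcyclohex-2-en-1-yl]-7-methoxychromen-2-one | COc1cc2oc(=O)ccc2cc1[C@H]1C=C(C)CC[C@@]1(C)C=C | intermediate
16 | umbelliferone (7-hydroxychromen-2-one) | O=c1ccc2ccc(O)cc2o1 | starting material
17 | 7-hydroxy-8-iodochromen-2-one | O=c1ccc2ccc(O)c(I)c2o1 | intermediate
18 | 8-iodo-7-methoxychromen-2-one | COc1ccc2ccc(=O)oc2c1I | intermediate
19 | 7-methoxy-8-[(E)-2-[(1S,2S)-2-(7-methoxy-2-oxochromen-6-yl)-1,4-dimethylcyclohex-3-en-1-yl]ethenyl]chromen-2-one | COc1cc2oc(=O)ccc2cc1[C@H]1C=C(C)CC[C@@]1(C)/C=C/c1c(OC)ccc2ccc(=O)oc12 | target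

Total step count: 12. Longest linear sequence: 8 steps (steps 1, 2, 3, 4, 7, 8, 9, 12).

Steps most likely to fail

1. Step 7. The aldehyde carries two similar α-alkyl groups (CH3 versus CH2CH2R), whereas this dual catalysis is best established for α-aryl aldehydes. The enamine may therefore form as a geometric mixture and the diastereoselectivity at C6' may erode, while C1' stays under ligand control. The fallback sets out from 6 and comes back at 14, moving the introduction of the quaternary methyl to a point where the ring controls it. Commercial methyl 5-oxohexanoate would be methylenated (Ph3PCH3Br, KN(SiMe3)2, THF) to methyl 5-methylhex-5-enoate F1 and reduced (iBu2AlH, CH2Cl2, −78 °C) to 5-methylhex-5-enal F2. The linear-aldehyde variant of the dual catalysis ([Ir(cod)Cl]2, the same (R)-ligand, a diarylprolinol trimethylsilyl ether as secondary amine, (MeO)2P(O)OH, ClCH2CH2Cl, 25 °C) should couple F2 with 6 to (3S)-3-(7-methoxy-2-oxochromen-6-yl)-2-(3-methylbut-3-enyl)pent-4-enal F3, in which only the benzylic centre matters and has the same spatial arrangement as C1' of 13. Metathesis under the conditions of step 8 should close ring C to (2S)-2-(7-methoxy-2-oxochromen-6-yl)-4-methylcyclohex-3-ene-1-carbaldehyde F4. Deprotonation (KN(SiMe3)2, THF, −78 °C) and MeI should then alkylate the exocyclic enolate on the face away from the neighbouring aryl group, giving 14 with methyl trans to aryl.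

2. Step 12. Migratory insertion of the di-ortho-substituted arylpalladium species into the neopentyl-type vinyl group may be slow, so that reductive deiodination of 18 or arylation of a coumarin C3=C4 bond competes. The fallback sets out from 14 and comes back at 19, replacing the Heck insertion by an olefination that builds C7'=C8' with boron on C8', followed by cross-coupling. Takai–Utimoto boryl-olefination of 14 (CrCl2, LiI, Cl2CHB(pin), THF, rt) should give the E-alkenylboronate 7-methoxy-6-[(1S,6S)-3,6-dimethyl-6-[(E)-2-(4,4,5,5-tetramethyl-1,3,2-dioxaborolan-2-yl)ethenyl]cyclohex-2-en-1-yl]chromen-2-one F5. Suzuki–Miyaura coupling of F5 with 18 (PdCl2(dppf), K3PO4, THF/H2O, 60 °C; mildly acidic work-up) should give 19 with retention of the alkene geometry.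

3. Step 3. Hydrodebromination may outrun CO insertion on the electron-rich ortho-methoxy aryl bromide, or a palladium hydride may reduce the pyranone alkene. The fallback sets out from 4 and comes back at 5, installing the formyl carbon as a vinyl group and cleaving it. Suzuki–Miyaura vinylation of 4 (potassium vinyltrifluoroborate, PdCl2(dppf), Et3N, n-PrOH, 90 °C) should give 6-ethenyl-7-methoxychromen-2-one F6. Lemieux–Johnson cleavage (OsO4 cat., NaIO4, 2,6-lutidine, dioxane/H2O, rt) should give 5, the electron-rich styrene alkene being dihydroxylated in preference to the electron-poor lactone alkene.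

Further compounds
F1 | step 7 | methyl 5-methylhex-5-enoate | COC(=O)CCCC(C)=C
F2 | step 7 | 5-methylhex-5-enal | O=CCCCC(C)=C
F3 | step 7 | (3S)-3-(7-methoxy-2-oxochromen-6-yl)-2-(3-methylbut-3-enyl)pent-4-enal (C2 left undefined) | COc1cc2oc(=O)ccc2cc1[C@@H](C=C)C(CCC(C)=C)C=O
F4 | step 7 | (2S)-2-(7-methoxy-2-oxochromen-6-yl)-4-methylcyclohex-3-ene-1-carbaldehyde (C1 left undefined) | COc1cc2oc(=O)ccc2cc1[C@H]1C=C(C)CCC1C=O
F5 | step 12 | 7-methoxy-6-[(1S,6S)-3,6-dimethyl-6-[(E)-2-(4,4,5,5-tetramethyl-1,3,2-dioxaborolan-2-yl)ethenyl]cyclohex-2-en-1-yl]chromen-2-one | COc1cc2oc(=O)ccc2cc1[C@H]1C=C(C)CC[C@@]1(C)/C=C/B1OC(C)(C)C(C)(C)O1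
F6 | step 3 | 6-ethenyl-7-methoxychromen-2-one | COc1cc2oc(=O)ccc2cc1C=C
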